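**Retrosynthetic overview**
1. Atom labels: C1 is the ester carbonyl and C2 the CH(CH3). C3 to C6 are the four carbons of the 1,2-dioxane (O–O bridges C3 and C6), C7 and C8 the two tether CH2 groups, and C9 to C14 the cyclohexenone ring A (C9=C10, C11=O, C14 gem-dimethyl).
2. Feature used: quaternary C6 holds a peroxide oxygen and is bonded to the C7 methylene, the pattern left when a C6–C7 2,2-disubstituted epoxide is opened at its tertiary carbon. Methyl and CH2R on C6 are too alike for conformational control, so C6 must be set stereospecifically.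
3. Late disconnections: C11=O (allylic oxidation of ring A), C7–C8 (Wittig olefination, then diimide; ring A is bought intact as β-cyclocitral), and the C1 ester (oxidative cleavage of a vinyl group).
4. Key disconnection O–C6: a transient oxirane (step 9) is followed by the 1,2-dioxane (step 11), the only ring of the target that is built. It closes 6-exo by attack of a C3 hydroperoxide on the (R)-epoxide with inversion. C6 comes from (S)-2-methylglycidol; C2 and C3 come from an anti crotylboration and an invertive peroxide SN2.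
5. The epoxide is kept latent as C6–OSiEt3/C7–OTs until C3 carries the protected peroxide. A γ-hydroxy aldehyde would form a lactol, and a free C3 carbinol facing the tertiary epoxide would close 5-exo to a tetrahydrofuran.

Key step: step 11

Assumption: the (S) enantiomer of the phosphoric acid is taken to deliver the crotyl group to the Si face of aldehyde 7, by analogy with the Re-face preference of the (R) acid; the configuration of 10 would be checked (Mosher esters) before going on, and the mirror-image catalyst is equally available.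
Assumption: olefin 29 is drawn as the E isomer; the Z isomer gives the same product in step 19.
Remark: descriptors in brackets use the atom labels above. C3 (step 8) and C6 (step 11) are truly inverted; the letter changes at C2 (step 12) and C6 (step 19) come only from CIP priorities.

**Step 1**
Reactants: 1 (S)-2-methylglycidol; 2 allylmagnesium bromide
Product: 3 (2R)-2-methylhex-5-ene-1,2-diol
Conditions: 2 (3 equiv), CuI (10 mol %), THF/Et2O, −40 to 0 °C; aq NH4Cl
Reagents that add atoms: none
Why: Copper-catalysed Grignard opening of an epoxide (SN2) takes place at the unsubstituted ring CH2, which becomes C5; the C6 stereocentre is not touched, and a Payne shift of the alkoxide would be degenerate, so it cannot erode the configuration.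

**Step 2**
Reactants: 3 (2R)-2-methylhex-5-ene-1,2-diol
Product: 4 (2R)-2-hydroxy-2-methylhex-5-en-1-yl 4-methylbenzenesulfonate
Conditions: TsCl (1.05 equiv), Et3N, DMAP (cat.), CH2Cl2, 0 °C
Reagents that add atoms: 4-toluenesulfonyl chloride, Cc1ccc(cc1)S(=O)(=O)Cl
Why: Selective sulfonylation, since the primary C7 hydroxyl reacts far faster than the tertiary C6 hydroxyl.

**Step 3**
Reactants: 4 (2R)-2-hydroxy-2-methylhex-5-en-1-yl 4-methylbenzenesulfonate
Product: 5 (2R)-2-methyl-2-(triethylsilyloxy)hex-5-en-1-yl 4-methylbenzenesulfonate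
Conditions: Et3SiOTf, 2,6-lutidine, CH2Cl2, −78 to 0 °C
Reagents that add atoms: triethylsilyl trifluoromethanesulfonate, CC[Si](CC)(CC)OS(=O)(=O)C(F)(F)F
Why: Silyl triflate silylation of a tertiary alcohol; the ether blocks lactol formation with the coming C3 aldehyde and stores the epoxide as a base-triggered silyloxy tosylate that tolerates the acid catalyst of step 5.

**Step 4**
Reactants: 5 (2R)-2-methyl-2-(triethylsilyloxy)hex-5-en-1-yl 4-methylbenzenesulfonate
Product: 7 (2R)-2-methyl-5-oxo-2-(triethylsilyloxy)pentyl 4-methylbenzenesulfonate, via secondary ozonide 6 (not isolated)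
Conditions: O3, CH2Cl2, −78 °C; then Me2S, −78 °C to rt
Reagents that add atoms: ozone, [O-][O+]=O
Why: Ozonolysis (Criegee mechanism) with reductive work-up cleaves the only alkene to the C3 aldehyde, while the sulfonate and silyl ether are inert.

**Step 5**
Reactants: 7 (2R)-2-methyl-5-oxo-2-(triethylsilyloxy)pentyl 4-methylbenzenesulfonate; 8 (E)-crotylboronic acid pinacol ester
Product: 10 (2R,5R,6S)-5-hydroxy-2,6-dimethyl-2-(triethylsilyloxy)oct-7-en-1-yl 4-methylbenzenesulfonate (2S,3R,6R), via pinacol borate 9 (not isolated)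
Conditions: 8 (1.3 equiv), (S)-TRIP [(S)-3,3'-bis(2,4,6-triisopropylphenyl)-1,1'-binaphthyl-2,2'-diyl hydrogen phosphate, 5 mol %], 4 Å MS, toluene, −30 °C; then aq NaHCO3
Reagents that add atoms: none
Why: Chiral-phosphoric-acid-catalysed crotylboration runs through a closed Zimmerman–Traxler chair, so the E boronate sets the anti C2/C3 relationship and the (S) acid directs attack to the Si face of the aldehyde (2S,3R); wrong-face product is a diastereomer because of C6 and should be removable.

**Step 6**
Reactants: 10 (2R,5R,6S)-5-hydroxy-2,6-dimethyl-2-(triethylsilyloxy)oct-7-en-1-yl 4-methylbenzenesulfonate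
Product: 11 (2R,5R,6S)-2,6-dimethyl-5-(methylsulfonyloxy)-2-(triethylsilyloxy)oct-7-en-1-yl 4-methylbenzenesulfonate (2S,3R,6R)
Conditions: MsCl, Et3N, CH2Cl2, −10 °C
Reagents that add atoms: methanesulfonyl chloride, CS(=O)(=O)Cl
Why: Standard mesylation of the only free hydroxyl; the C3–O bond is not broken, so the configuration is retained.

**Step 7**
Reactants: 12 2,3-dimethylbut-2-ene
Product: 14 2-methoxyprop-2-yl hydroperoxide, via acetone O-oxide 13 (not isolated)
Conditions: O3, MeOH/CH2Cl2, −78 °C; N2 purge, concentration below rt behind a shield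
Reagents that add atoms: ozone, [O-][O+]=O; methanol, CO
Why: Ozonolysis in a participating solvent, in which methanol traps the Criegee carbonyl oxide 13 to give the hydroperoxy ketal.

**Step 8**
Reactants: 11 (2R,5R,6S)-2,6-dimethyl-5-(methylsulfonyloxy)-2-(triethylsilyloxy)oct-7-en-1-yl 4-methylbenzenesulfonate; 14 2-methoxyprop-2-yl hydroperoxide
Product: 15 (2R,5S,6S)-5-[(2-methoxypropan-2-yl)peroxy]-2,6-dimethyl-2-(triethylsilyloxy)oct-7-en-1-yl 4-methylbenzenesulfonate (2S,3S,6R)
Conditions: 14 (2.5 equiv), CsOH·H2O (2 equiv), DMF, 0 °C to rt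
Reagents that add atoms: none
Why: SN2 alkylation of a hydroperoxide anion (an α-effect nucleophile of low basicity) by the secondary mesylate inverts C3 to S; the neopentyl-type C7 tosylate is far slower, and the excess of 14 over the base leaves no free hydroxide for the silyl ether.

**Step 9**
Reactants: 15 (2R,5S,6S)-5-[(2-methoxypropan-2-yl)peroxy]-2,6-dimethyl-2-(triethylsilyloxy)oct-7-en-1-yl 4-methylbenzenesulfonate
Product: 17 (2R)-2-{(3S,4S)-3-[(2-methoxypropan-2-yl)peroxy]-4-methylhex-5-en-1-yl}-2-methyloxirane (2S,3S,6R), via C6 ammonium alkoxide 16 (not isolated)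
Conditions: Bu4NF (1.2 equiv), THF, 0 °C to rt
Reagents that add atoms: none
Why: Fluoride desilylation frees the C6 alkoxide, which displaces the neighbouring primary tosylate (3-exo-tet Williamson closure); the C6–O bond is never broken, so C6 stays R, and the perketal is stable to base.

**Step 10**
Reactants: 17 (2R)-2-{(3S,4S)-3-[(2-methoxypropan-2-yl)peroxy]-4-methylhex-5-en-1-yl}-2-methyloxirane
Product: 18 (2R)-2-[(3S,4S)-3-hydroperoxy-4-methylhex-5-en-1-yl]-2-methyloxirane (2S,3S,6R)
Conditions: PPTS (5 mol %), MeOH/CH2Cl2 (1:4), 0 °C; aq NaHCO3 quench; used at once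
Reagents that add atoms: none
Why: Acid-catalysed transketalisation, in which the acyclic perketal ionises to the 2-methoxyprop-2-yl cation much faster than the epoxide is opened under pyridinium buffering; any ring closure that starts here already gives 19.

**Step 11**
Reactants: 18 (2R)-2-[(3S,4S)-3-hydroperoxy-4-methylhex-5-en-1-yl]-2-methyloxirane
Product: 19 {(3S,6S)-6-[(2S)-but-3-en-2-yl]-3-methyl-1,2-dioxan-3-yl}methanol (2S,3S,6S)
Conditions: (+)-camphor-10-sulfonic acid (10 mol %), CH2Cl2 (0.01 M), −20 to 0 °C; Et3N quench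
Reagents that add atoms: none
Why: Protonation of the epoxide oxygen weakens the more substituted C6–O bond, and the terminal oxygen of the C3 hydroperoxide attacks C6 opposite to the departing oxygen before a free tertiary cation can form, so the O–C6 bond is made with inversion and C7 is released as CH2OH. The closest known reaction type is the acid-promoted exo opening of epoxides and oxetanes by tethered hydroperoxides, the peroxide counterpart of the sulfonic-acid-mediated closure of epoxy alcohols to cyclic ethers at a tertiary carbon. The one ring formed, the 1,2-dioxane, closes in the 6-exo-tet mode through a chair with the C3 butenyl group equatorial, which places C7 equatorial and the C6 methyl axial. The only new stereocentre, C6, is controlled by the configuration of the epoxide inherited from the glycidol and not by any chair preference, while C2 and C3 are spectators. The step needs attack at C6 rather than C7 and substitution without ionisation: ring size (six against seven) and the tertiary against primary polarisation both point to C6, and the weak acid, unpolar solvent, low temperature and high dilution should keep the pathway concerted and intramolecular. Because C1 is still a vinyl group there is no carbonyl next to C2, so the secondary hydroperoxide has no β-elimination path.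

**Step 12**
Reactants: 19 {(3S,6S)-6-[(2S)-but-3-en-2-yl]-3-methyl-1,2-dioxan-3-yl}methanol
Product: 21 (2R)-2-[(3S,6S)-6-(hydroxymethyl)-6-methyl-1,2-dioxan-3-yl]propanal, via secondary ozonide 20 (not isolated)
Conditions: O3, CH2Cl2, −78 °C; then Me2S, −78 °C to rt
Reagents that add atoms: ozone, [O-][O+]=O
Why: Ozonolysis of the monosubstituted alkene; the dialkyl peroxide and the alcohol are inert to O3 and Me2S, and the neutral work-up avoids epimerisation at C2 and β-elimination of the peroxide.

**Step 13**
Reactants: 21 (2R)-2-[(3S,6S)-6-(hydroxymethyl)-6-methyl-1,2-dioxan-3-yl]propanal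
Product: 22 (2R)-2-[(3S,6S)-6-(hydroxymethyl)-6-methyl-1,2-dioxan-3-yl]propanoic acid
Conditions: NaClO2, NaH2PO4, 2-methylbut-2-ene, t-BuOH/H2O, 0 °C to rt
Reagents that add atoms: sodium chlorite, [Na+].[O-]Cl=O
Why: Pinnick oxidation in a weakly acidic buffer oxidises only the aldehyde, leaves the C7 alcohol and the O–O bond alone, and does not enolise C2.

**Step 14**
Reactants: 22 (2R)-2-[(3S,6S)-6-(hydroxymethyl)-6-methyl-1,2-dioxan-3-yl]propanoic acid
Product: 23 methyl (2R)-2-[(3S,6S)-6-(hydroxymethyl)-6-methyl-1,2-dioxan-3-yl]propanoate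
Conditions: Me3SiCHN2, toluene/MeOH (4:1), 0 °C
Reagents that add atoms: (trimethylsilyl)diazomethane, C[Si](C)(C)C=[N+]=[N-]
Why: Diazoalkane esterification works without base, so the β-peroxy carboxyl unit is not exposed to E1cB opening of the dioxane.

**Step 15**
Reactants: 23 methyl (2R)-2-[(3S,6S)-6-(hydroxymethyl)-6-methyl-1,2-dioxan-3-yl]propanoate
Product: 24 methyl (2R)-2-[(3S,6S)-6-formyl-6-methyl-1,2-dioxan-3-yl]propanoate
Conditions: Dess–Martin periodinane, CH2Cl2, 0 °C to rt
Reagents that add atoms: none
Why: Dess–Martin oxidation of the neopentyl-type primary alcohol under non-basic conditions; the aldehyde has no α-hydrogen, so C6 cannot epimerise.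

**Step 16**
Reactants: 25 β-cyclocitral
Product: 26 β-cyclogeraniol
Conditions: NaBH4, MeOH, 0 °C
Reagents that add atoms: none
Why: Borohydride 1,2-reduction of the hindered enal.

**Step 17**
Reactants: 26 β-cyclogeraniol
Product: 27 [(2,6,6-trimethylcyclohex-1-en-1-yl)methyl]triphenylphosphonium bromide
Conditions: PPh3·HBr, MeOH, rt
Reagents that add atoms: triphenylphosphine hydrobromide, [Br-].c1ccc(cc1)[PH+](c1ccccc1)c1ccccc1
Why: Phosphonium salt formation from an allylic alcohol, in which acid activation of the hydroxyl is followed by capture with PPh3, as is routine for cyclogeranyl and ionyl alcohols.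

**Step 18**
Reactants: 24 methyl (2R)-2-[(3S,6S)-6-formyl-6-methyl-1,2-dioxan-3-yl]propanoate; 27 [(2,6,6-trimethylcyclohex-1-en-1-yl)methyl]triphenylphosphonium bromide
Product: 29 methyl (2R)-2-{(3S,6S)-6-methyl-6-[(E)-2-(2,6,6-trimethylcyclohex-1-en-1-yl)ethenyl]-1,2-dioxan-3-yl}propanoate, via allylic ylide 28 (not isolated)
Conditions: 27 (1.3 equiv), NaN(SiMe3)2 (1.2 equiv), THF, −78 to 0 °C; then 24, −78 °C to rt
Reagents that add atoms: none
Why: Wittig olefination forms C7=C8; the semi-stabilised ylide is too weak a base to deprotonate C2–H or C3–H and adds first to the non-enolisable, inductively activated aldehyde, and the olefin geometry does not matter.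

**Step 19**
Reactants: 29 methyl (2R)-2-{(3S,6S)-6-methyl-6-[(E)-2-(2,6,6-trimethylcyclohex-1-en-1-yl)ethenyl]-1,2-dioxan-3-yl}propanoate
Product: 30 methyl (2R)-2-{(3S,6R)-6-methyl-6-[2-(2,6,6-trimethylcyclohex-1-en-1-yl)ethyl]-1,2-dioxan-3-yl}propanoate
Conditions: KO2CN=NCO2K (excess, in portions), AcOH, MeOH/CH2Cl2, 0 °C to rt
Reagents that add atoms: none
Why: Diimide reduction (concerted syn transfer of two hydrogens) discriminates by substitution, so the 1,2-disubstituted C7=C8 is saturated and the tetrasubstituted C9=C10 is left, and the O–O bond, which catalytic hydrogenation would cleave, is not touched.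

**Step 20**
Reactants: 30 methyl (2R)-2-{(3S,6R)-6-methyl-6-[2-(2,6,6-trimethylcyclohex-1-en-1-yl)ethyl]-1,2-dioxan-3-yl}propanoate
Product: 31 methyl diacarnoate A, methyl (2R)-2-{(3S,6R)-6-methyl-6-[2-(2,6,6-trimethyl-3-oxocyclohex-1-en-1-yl)ethyl]-1,2-dioxan-3-yl}propanoate
Conditions: CrO3, 3,5-dimethylpyrazole, CH2Cl2, −20 °C
Reagents that add atoms: chromium trioxide, O=[Cr](=O)=O
Why: Allylic oxidation with the CrO3–3,5-dimethylpyrazole complex should convert the ring methylene C11, whose pseudo-axial C–H overlaps with the C9=C10 π bond, into the enone carbonyl; C8H2 is shielded by the C14 gem-dimethyl group, the C10 methyl is less reactive, and ester and dialkyl peroxide resist hexavalent chromium.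

**Compound list**
1 | (S)-2-methylglycidol | C[C@]1(CO)CO1 | starting material
2 | allylmagnesium bromide | C=CC[Mg]Br | starting material
3 | (2R)-2-methylhex-5-ene-1,2-diol | C[C@](O)(CO)CCC=C | intermediate
4 | (2R)-2-hydroxy-2-methylhex-5-en-1-yl 4-methylbenzenesulfonate | C[C@](O)(COS(=O)(=O)c1ccc(C)cc1)CCC=C | intermediate
5 | (2R)-2-methyl-2-(triethylsilyloxy)hex-5-en-1-yl 4-methylbenzenesulfonate | C[C@](O[Si](CC)(CC)CC)(COS(=O)(=O)c1ccc(C)cc1)CCC=C | intermediate
6 | secondary ozonide of 5 (1,2,4-trioxolane, both epimers at the acetal carbon) | C[C@](O[Si](CC)(CC)CC)(COS(=O)(=O)c1ccc(C)cc1)CCC1OCOO1 | intermediate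
7 | (2R)-2-methyl-5-oxo-2-(triethylsilyloxy)pentyl 4-methylbenzenesulfonate | C[C@](O[Si](CC)(CC)CC)(COS(=O)(=O)c1ccc(C)cc1)CCC=O | intermediate
8 | (E)-crotylboronic acid pinacol ester | C/C=C/CB1OC(C)(C)C(C)(C)O1 | starting material
9 | pinacol borate of 10 | C=C[C@H](C)[C@H](OB1OC(C)(C)C(C)(C)O1)CC[C@@](C)(O[Si](CC)(CC)CC)COS(=O)(=O)c1ccc(C)cc1 | intermediate
10 | (2R,5R,6S)-5-hydroxy-2,6-dimethyl-2-(triethylsilyloxy)oct-7-en-1-yl 4-methylbenzenesulfonate | C=C[C@H](C)[C@H](O)CC[C@@](C)(O[Si](CC)(CC)CC)COS(=O)(=O)c1ccc(C)cc1 | intermediate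
11 | (2R,5R,6S)-2,6-dimethyl-5-(methylsulfonyloxy)-2-(triethylsilyloxy)oct-7-en-1-yl 4-methylbenzenesulfonate | C=C[C@H](C)[C@H](OS(C)(=O)=O)CC[C@@](C)(O[Si](CC)(CC)CC)COS(=O)(=O)c1ccc(C)cc1 | intermediate
12 | 2,3-dimethylbut-2-ene | CC(C)=C(C)C | starting material
13 | acetone O-oxide | CC(C)=[O+][O-] | intermediate
14 | 2-methoxyprop-2-yl hydroperoxide | COC(C)(C)OO | intermediate
15 | (2R,5S,6S)-5-[(2-methoxypropan-2-yl)peroxy]-2,6-dimethyl-2-(triethylsilyloxy)oct-7-en-1-yl 4-methylbenzenesulfonate | C=C[C@H](C)[C@@H](OOC(C)(C)OC)CC[C@@](C)(O[Si](CC)(CC)CC)COS(=O)(=O)c1ccc(C)cc1 | intermediate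
16 | tetrabutylammonium C6 alkoxide from 15 | C=C[C@H](C)[C@@H](OOC(C)(C)OC)CC[C@@](C)([O-])COS(=O)(=O)c1ccc(C)cc1.CCCC[N+](CCCC)(CCCC)CCCC | intermediate
17 | (2R)-2-{(3S,4S)-3-[(2-methoxypropan-2-yl)peroxy]-4-methylhex-5-en-1-yl}-2-methyloxirane | C=C[C@H](C)[C@@H](OOC(C)(C)OC)CC[C@]1(C)CO1 | intermediate
18 | (2R)-2-[(3S,4S)-3-hydroperoxy-4-methylhex-5-en-1-yl]-2-methyloxirane | C=C[C@H](C)[C@@H](OO)CC[C@]1(C)CO1 | intermediate
19 | {(3S,6S)-6-[(2S)-but-3-en-2-yl]-3-methyl-1,2-dioxan-3-yl}methanol | C=C[C@H](C)[C@@H]1CC[C@@](C)(CO)OO1 | intermediate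
20 | secondary ozonide of 19 (both epimers at the acetal carbon) | C1(OCOO1)[C@H](C)[C@@H]2CC[C@@](C)(CO)OO2 | intermediate
21 | (2R)-2-[(3S,6S)-6-(hydroxymethyl)-6-methyl-1,2-dioxan-3-yl]propanal | O=C[C@H](C)[C@@H]1CC[C@@](C)(CO)OO1 | intermediate
22 | (2R)-2-[(3S,6S)-6-(hydroxymethyl)-6-methyl-1,2-dioxan-3-yl]propanoic acid | OC(=O)[C@H](C)[C@@H]1CC[C@@](C)(CO)OO1 | intermediate
23 | methyl (2R)-2-[(3S,6S)-6-(hydroxymethyl)-6-methyl-1,2-dioxan-3-yl]propanoate | COC(=O)[C@H](C)[C@@H]1CC[C@@](C)(CO)OO1 | intermediate
24 | methyl (2R)-2-[(3S,6S)-6-formyl-6-methyl-1,2-dioxan-3-yl]propanoate | COC(=O)[C@H](C)[C@@H]1CC[C@@](C)(C=O)OO1 | intermediate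
25 | β-cyclocitral | CC1=C(C=O)C(C)(C)CCC1 | starting material
26 | β-cyclogeraniol | CC1=C(CO)C(C)(C)CCC1 | intermediate
27 | [(2,6,6-trimethylcyclohex-1-en-1-yl)methyl]triphenylphosphonium bromide | CC1=C(C[P+](c2ccccc2)(c2ccccc2)c2ccccc2)C(C)(C)CCC1.[Br-] | intermediate
28 | [(2,6,6-trimethylcyclohex-1-en-1-yl)methylidene]triphenylphosphorane | CC1=C(C=P(c2ccccc2)(c2ccccc2)c2ccccc2)C(C)(C)CCC1 | intermediate
29 | methyl (2R)-2-{(3S,6S)-6-methyl-6-[(E)-2-(2,6,6-trimethylcyclohex-1-en-1-yl)ethenyl]-1,2-dioxan-3-yl}propanoate | COC(=O)[C@H](C)[C@@H]1CC[C@@](C)(/C=C/C2=C(C)CCCC2(C)C)OO1 | intermediate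
30 | methyl (2R)-2-{(3S,6R)-6-methyl-6-[2-(2,6,6-trimethylcyclohex-1-en-1-yl)ethyl]-1,2-dioxan-3-yl}propanoate | COC(=O)[C@H](C)[C@@H]1CC[C@@](C)(CCC2=C(C)CCCC2(C)C)OO1 | intermediate
31 | methyl diacarnoate A | COC(=O)[C@H](C)[C@@H]1CC[C@@](C)(CCC2=C(C)C(=O)CCC2(C)C)OO1 | target

**Step count**
Total: 20 steps (17 in the main line, 1 for the peroxide reagent, 2 for the phosphonium salt).
Longest linear sequence: 17 steps (steps 1–6, 8–15, 18–20).

**Three steps most likely to fail**

1. Step 8 (peroxide SN2 at C3).
   - **What may go wrong:** Substitution at the β-branched secondary carbon is slow. E2 loss of the mesylate through the allylic C2–H, and Kornblum–DeLaMare breakdown of the perketal on long contact with base, may overtake it.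
   - **Fallback:** There is no substitution at C3; the C3–O bond is made by conjugate addition. The fallback sets out from aldehyde 7 and comes back at hydroxy ester 23.
   - **Sequence:** Wittig olefination of 7 with methyl 2-(triphenylphosphoranylidene)propanoate in CH2Cl2 should give the (E)-2-methyl enoate F1. Bu4NF then closes the oxirane as in step 9 to the epoxy enoate F2. Perhydrolysis with ethereal H2O2 and catalytic H3PMo12O40 should open the tertiary C6–O bond with inversion to the β-hydroxy hydroperoxide F3. Catalytic Et2NH in CF3CH2OH then brings about the 6-exo-trig peroxy-Michael addition to 23.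
   - **Cost:** C6 is still set by inversion. C3 and C2 would rest on the chair preference and on protonation of the ester enolate, so 23 would have to be separated from its isomers.

2. Step 11 (key closure).
   - **What may go wrong:** Partial ionisation at C6 would cost stereochemical fidelity. A hydride shift of the Meinwald type, or acid-induced heterolysis of the secondary hydroperoxide, may also intervene.
   - **Fallback:** The roles of the two carbons are exchanged. The fallback sets out from mesylate 11 and comes back at dioxane 19.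
   - **Sequence:** Bu4NF should convert 11 into the epoxy mesylate F4, since the 3-exo closure on the primary tosylate is faster than the 5-exo attack on the hindered C3 mesylate. Ethereal H2O2 with catalytic H3PMo12O40 should open the epoxide at C6 with inversion, with a large excess of external nucleophile, to the tertiary hydroperoxide F5. Cs2CO3 in DMF deprotonates only the hydroperoxide, which displaces the C3 mesylate in a 6-exo-tet SN2 with inversion to give 19.
   - **Outcome:** Both inversions are the same as in the main line, so the same stereoisomer results, and no secondary hydroperoxide ever meets acid.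

3. Step 20 (allylic oxidation).
   - **What may go wrong:** Site selectivity among C11H2, C8H2 and the C10 methyl may be poor, and the C3–H next to the peroxide may be attacked on the most advanced material.
   - **Fallback:** Ring A is oxidised before the coupling. The fallback sets out from β-cyclogeraniol 26, uses aldehyde 24, and comes back at target 31.
   - **Sequence to the salt:** Ac2O/pyridine gives β-cyclogeranyl acetate F6. CrO3/3,5-dimethylpyrazole oxidises the ring methylene of this simple, peroxide-free substrate to the oxo acetate F7. K2CO3/MeOH frees the hydroxymethyl enone F8. An Appel reaction (CBr4, PPh3) gives the bromomethyl enone F9, and PPh3 in toluene gives the oxo phosphonium bromide F10.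
   - **Coupling:** NaN(SiMe3)2 forms the vinylogous acyl ylide F11, which is condensed with 24 to the dienone F12. Diimide as in step 19 then saturates C7=C8 and leaves the tetrasubstituted enone, giving 31.

**Further compounds**
F1 | step 8 | methyl (2E,6R)-2,6-dimethyl-7-(tosyloxy)-6-(triethylsilyloxy)hept-2-enoate | COC(=O)/C(C)=C/CC[C@@](C)(O[Si](CC)(CC)CC)COS(=O)(=O)c1ccc(C)cc1
F2 | step 8 | methyl (2E)-2-methyl-5-[(2R)-2-methyloxiran-2-yl]pent-2-enoate | COC(=O)/C(C)=C/CC[C@]1(C)CO1
F3 | step 8 | methyl (2E,6S)-6-hydroperoxy-7-hydroxy-2,6-dimethylhept-2-enoate | COC(=O)/C(C)=C/CC[C@@](C)(CO)OO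
F4 | step 11 | (3R,4S)-4-methyl-1-[(2R)-2-methyloxiran-2-yl]hex-5-en-3-yl methanesulfonate | C=C[C@H](C)[C@H](OS(C)(=O)=O)CC[C@]1(C)CO1
F5 | step 11 | (3S,4R,7S)-7-hydroperoxy-8-hydroxy-3,7-dimethyloct-1-en-4-yl methanesulfonate | C=C[C@H](C)[C@H](OS(C)(=O)=O)CC[C@@](C)(CO)OO
F6 | step 20 | β-cyclogeranyl acetate | CC(=O)OCC1=C(C)CCCC1(C)C
F7 | step 20 | (2,6,6-trimethyl-3-oxocyclohex-1-en-1-yl)methyl acetate | CC(=O)OCC1=C(C)C(=O)CCC1(C)C
F8 | step 20 | 3-(hydroxymethyl)-2,4,4-trimethylcyclohex-2-en-1-one | OCC1=C(C)C(=O)CCC1(C)C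
F9 | step 20 | 3-(bromomethyl)-2,4,4-trimethylcyclohex-2-en-1-one | BrCC1=C(C)C(=O)CCC1(C)C
F10 | step 20 | [(2,6,6-trimethyl-3-oxocyclohex-1-en-1-yl)methyl]triphenylphosphonium bromide | CC1=C(C[P+](c2ccccc2)(c2ccccc2)c2ccccc2)C(C)(C)CCC1=O.[Br-]
F11 | step 20 | [(2,6,6-trimethyl-3-oxocyclohex-1-en-1-yl)methylidene]triphenylphosphorane | CC1=C(C=P(c2ccccc2)(c2ccccc2)c2ccccc2)C(C)(C)CCC1=O
F12 | step 20 | methyl (2R)-2-{(3S,6S)-6-methyl-6-[(E)-2-(2,6,6-trimethyl-3-oxocyclohex-1-en-1-yl)ethenyl]-1,2-dioxan-3-yl}propanoate | COC(=O)[C@H](C)[C@@H]1CC[C@@](C)(/C=C/C2=C(C)C(=O)CCC2(C)C)OO1
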